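Ring numbering used here: C1 (C=O) – C2 (acyl-bearing) – C3 (enol C–OH) – C4H2 – C5H2 – C6H(OH).
Retrosynthesis: cut the exocyclic C2–acyl bond first (C-acylation of a 1,3-dione by 13-phenyltridecanoic acid), then the ring bonds C3–C4 and C5–C6 together, which lifts C4–C5 out as a two-carbon dienophile (allyl acrylate, whose ester carbon leaves later as CO2).
Enabling feature: C3 and C6 both carry oxygen and stand 1,4 across the C4–C5 bridge; tied through the C6 oxygen, C6–C1–C2–C3 and that oxygen are the five ring atoms of a furan-2,4-dione (tetronic acid), i.e. a 2,4-dioxygenated furan whose [4+2] adduct with a C2 unit, once its oxygen bridge opens, is the carbocycle with C3=O and C6–O in place.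
Forward: tetronic acid → chiral 4-aminofuranone → 4-amino-2-silyloxyfuran → cycloaddition/bridge opening (the six-membered ring, the only ring of the target, arises here) → deallylation, decarboxylation and amine hydrolysis → C-acylation → desilylation; the side-chain acid comes from one cross-coupling.
Stereochemistry: the single stereocentre (C6, S) is set in the cycloaddition by a recoverable C2-symmetric amine, trans-2,5-diphenylpyrrolidine, on the furan; no later step enolises that carbon.

Key step: step 4

Assumption: the β-triketone is drawn as one of its rapidly interconverting enol tautomers, so the carbinol carbon is the only fixed stereocentre; 2-phenylethylmagnesium chloride solution and trans-2,5-diphenylpyrrolidine are taken as commercial.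

Step 1
Reactants: 1 11-bromoundecanoic acid; 2 2-phenylethylmagnesium chloride
Product: 3 13-phenyltridecanoic acid
Conditions: 2 (2.5 equiv), Li2CuCl4 (3 mol %), THF, −20 → 0 °C; then 1 M HCl
Reagents that add atoms: none
Why: Li2CuCl4-catalysed cross-coupling of a primary alkyl bromide with an alkyl Grignard reagent tolerates the carboxylate formed by the first equivalent of 2 and joins the two sp3 carbons.

Step 2
Reactants: 4 tetronic acid (4-hydroxyfuran-2(5H)-one); 5 trans-2,5-diphenylpyrrolidine (the enantiomer giving the S carbinol centre in step 4)
Product: 6 4-(trans-2,5-diphenylpyrrolidin-1-yl)furan-2(5H)-one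
Conditions: toluene, AcOH (cat.), reflux, Dean–Stark trap
Reagents that add atoms: none
Why: Enaminone formation from a cyclic 1,3-dicarbonyl compound and a secondary amine occurs at the ketone-like C4 of tetronic acid with azeotropic removal of water, and the two stereocentres of the amine are carried in unchanged.

Step 3
Reactants: 6 4-(trans-2,5-diphenylpyrrolidin-1-yl)furan-2(5H)-one
Product: 7 4-(trans-2,5-diphenylpyrrolidin-1-yl)-2-{[tri(propan-2-yl)silyl]oxy}furan
Conditions: KN(SiMe3)2, THF, −78 °C; i-Pr3SiOTf, −78 → 0 °C; filtration under argon, used without chromatography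
Reagents that add atoms: triisopropylsilyl trifluoromethanesulfonate, CC(C)[Si](OS(=O)(=O)C(F)(F)F)(C(C)C)C(C)C
Why: Deprotonation at the oxygen-bearing CH2 (C5) gives the aromatic 2-oxidofuran, which the hard silyl triflate traps on oxygen, as in the standard preparations of 2-silyloxyfurans and of 1-amino-3-silyloxybutadienes from vinylogous amides.

Step 4
Reactants: 7 4-(trans-2,5-diphenylpyrrolidin-1-yl)-2-{[tri(propan-2-yl)silyl]oxy}furan; 8 prop-2-en-1-yl prop-2-enoate (allyl acrylate)
Product: 10 prop-2-en-1-yl (5S)-4-(trans-2,5-diphenylpyrrolidin-1-yl)-2-oxo-5-{[tri(propan-2-yl)silyl]oxy}cyclohex-3-ene-1-carboxylate (both C1 epimers), via oxa-bridged cycloadduct 9 (not isolated)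
Conditions: 8 (3 equiv), toluene, 0 → 40 °C
Reagents that add atoms: none
Why: Proposed new method: furan 7 is a cyclic 3-amino-1,1-dioxy diene whose C5 is an enamine β-carbon, so it should add the acrylate in a thermal, asynchronous normal-demand [4+2] cycloaddition (C5 to the acrylate CH2, the doubly oxygenated C2 to the ester-bearing carbon); in adduct 9 the bridgehead silyl ketal then ionises with loss of the bridging oxygen, pushed by the silyloxy oxygen and vinylogously by nitrogen, and the alkoxide so released takes the silyl group, which gives the vinylogous amide 10 irreversibly. The closest known reaction types are the Diels–Alder reactions of 1-amino-3-silyloxybutadienes that carry the same C2-symmetric pyrrolidine and the cycloaddition/oxa-bridge-opening cascades of 2-amino- and 2-silyloxyfurans; their union in a tetronic-acid-derived furan is the untested part. The carbocycle is closed by the intermolecular suprafacial [4+2] cycloaddition itself, both of its new ring bonds arising in that event, and the transient oxygen bridge is cleaved again, so the cyclohexene is the only ring formed. The new carbinol centre (C5 of 10, S) is controlled by the auxiliary, whose enantiomer is chosen to deliver it: nitrogen is conjugated and coplanar with the furan, the phenyl group on the pyrrolidine carbon next to furan C5 stands over one face of C5, and the dienophile must bond from the other face; the C2 axis makes both N–C rotamers equivalent, and because the control element sits on the diene the outcome does not depend on the endo/exo ratio, the ester-bearing centre being left uncontrolled and destroyed in step 5. The step needs cycloaddition instead of conjugate addition with rearomatisation, the regiochemistry that places the ester next to the new ketone, and bridge opening at the ketal carbon only; the donor pattern of 7 (amino at C4, two oxygens at C2) and the neutral, aprotic conditions are what should secure these.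

Step 5
Reactants: 10 prop-2-en-1-yl (5S)-4-(trans-2,5-diphenylpyrrolidin-1-yl)-2-oxo-5-{[tri(propan-2-yl)silyl]oxy}cyclohex-3-ene-1-carboxylate
Product: 13 (4S)-4-{[tri(propan-2-yl)silyl]oxy}cyclohexane-1,3-dione, via keto acid 11 (not isolated), via enaminone 12 (not isolated)
Conditions: Pd(PPh3)4 (3 mol %), morpholine (5 equiv), THF, 23 → 40 °C; then 1 M HCl, THF, 40 °C; 5 recovered from the aqueous phase after basification
Reagents that add atoms: water, O
Why: Tsuji–Trost deallylation of the allyl β-keto ester with morpholine as allyl acceptor gives the β-keto acid, which decarboxylates, and dilute acid then hydrolyses the vinylogous amide through its iminium form to the 1,3-dione while releasing the auxiliary, the triisopropylsilyl ether and the carbinol centre being expected to survive both stages.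

Step 6
Reactants: 13 (4S)-4-{[tri(propan-2-yl)silyl]oxy}cyclohexane-1,3-dione; 3 13-phenyltridecanoic acid
Product: 15 (6S)-3-hydroxy-2-(13-phenyltridecanoyl)-6-{[tri(propan-2-yl)silyl]oxy}cyclohex-2-en-1-one, via enol ester 14 (not isolated)
Conditions: DCC (1.2 equiv), DMAP (1.2 equiv), CH2Cl2, 0 → 23 °C
Reagents that add atoms: none
Why: Carbodiimide activation gives the enol ester (Steglich-type), which 4-(dimethylamino)pyridine converts by O-to-C acyl migration into the chelated β-triketone; C2 is the only carbon between the two ring carbonyls, so either enol ester leads to the same product.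

Step 7
Reactants: 15 (6S)-3-hydroxy-2-(13-phenyltridecanoyl)-6-{[tri(propan-2-yl)silyl]oxy}cyclohex-2-en-1-one
Product: 16 oleiferinone, (6S)-3,6-dihydroxy-2-(13-phenyltridecanoyl)cyclohex-2-en-1-one
Conditions: HF·pyridine, pyridine, THF, 0 → 23 °C
Reagents that add atoms: none
Why: Fluoride cleavage of the silyl ether under mildly acidic conditions frees the secondary alcohol without enolising the carbinol centre or dehydrating the ring.

Compound list
1 | 11-bromoundecanoic acid | OC(=O)CCCCCCCCCCBr | starting material
2 | 2-phenylethylmagnesium chloride | Cl[Mg]CCc1ccccc1 | starting material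
3 | 13-phenyltridecanoic acid | OC(=O)CCCCCCCCCCCCc1ccccc1 | intermediate
4 | tetronic acid (4-hydroxyfuran-2(5H)-one) | OC1=CC(=O)OC1 | starting material
5 | trans-2,5-diphenylpyrrolidine (single enantiomer; its hand is not drawn here or in the compounds that carry it) | N1C(c2ccccc2)CCC1c1ccccc1 | starting material
6 | 4-(trans-2,5-diphenylpyrrolidin-1-yl)furan-2(5H)-one | O=C1OCC(=C1)N1C(c2ccccc2)CCC1c1ccccc1 | intermediate
7 | 4-(trans-2,5-diphenylpyrrolidin-1-yl)-2-{[tri(propan-2-yl)silyl]oxy}furan | CC(C)[Si](Oc1cc(co1)N1C(c2ccccc2)CCC1c1ccccc1)(C(C)C)C(C)C | intermediate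
8 | prop-2-en-1-yl prop-2-enoate (allyl acrylate) | C=CC(=O)OCC=C | starting material
9 | prop-2-en-1-yl (1R,4S)-5-(trans-2,5-diphenylpyrrolidin-1-yl)-1-{[tri(propan-2-yl)silyl]oxy}-7-oxabicyclo[2.2.1]hept-5-ene-2-carboxylate (C2 epimers) | C=CCOC(=O)C1C[C@@H]2O[C@@]1(O[Si](C(C)C)(C(C)C)C(C)C)C=C2N1C(c2ccccc2)CCC1c1ccccc1 | intermediate (not isolated)
10 | prop-2-en-1-yl (5S)-4-(trans-2,5-diphenylpyrrolidin-1-yl)-2-oxo-5-{[tri(propan-2-yl)silyl]oxy}cyclohex-3-ene-1-carboxylate (C1 epimers) | C=CCOC(=O)C1C[C@H](O[Si](C(C)C)(C(C)C)C(C)C)C(=CC1=O)N1C(c2ccccc2)CCC1c1ccccc1 | intermediate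
11 | (5S)-4-(trans-2,5-diphenylpyrrolidin-1-yl)-2-oxo-5-{[tri(propan-2-yl)silyl]oxy}cyclohex-3-ene-1-carboxylic acid | OC(=O)C1C[C@H](O[Si](C(C)C)(C(C)C)C(C)C)C(=CC1=O)N1C(c2ccccc2)CCC1c1ccccc1 | intermediate (not isolated)
12 | (4S)-3-(trans-2,5-diphenylpyrrolidin-1-yl)-4-{[tri(propan-2-yl)silyl]oxy}cyclohex-2-en-1-one | O=C1C=C(N2C(c3ccccc3)CCC2c2ccccc2)[C@@H](O[Si](C(C)C)(C(C)C)C(C)C)CC1 | intermediate (not isolated)
13 | (4S)-4-{[tri(propan-2-yl)silyl]oxy}cyclohexane-1,3-dione | O=C1CC[C@H](O[Si](C(C)C)(C(C)C)C(C)C)C(=O)C1 | intermediate
14 | (4S)-3-oxo-4-{[tri(propan-2-yl)silyl]oxy}cyclohex-1-en-1-yl 13-phenyltridecanoate | O=C(CCCCCCCCCCCCc1ccccc1)OC1=CC(=O)[C@@H](O[Si](C(C)C)(C(C)C)C(C)C)CC1 | intermediate (not isolated)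
15 | (6S)-3-hydroxy-2-(13-phenyltridecanoyl)-6-{[tri(propan-2-yl)silyl]oxy}cyclohex-2-en-1-one | O=C(CCCCCCCCCCCCc1ccccc1)C1=C(O)CC[C@H](O[Si](C(C)C)(C(C)C)C(C)C)C1=O | intermediate
16 | oleiferinone, (6S)-3,6-dihydroxy-2-(13-phenyltridecanoyl)cyclohex-2-en-1-one | O=C(CCCCCCCCCCCCc1ccccc1)C1=C(O)CC[C@H](O)C1=O | target

Total steps: 7. Longest linear sequence: 6 (steps 2 to 7, from tetronic acid); step 1 supplies the side-chain acid for step 6.

Steps most likely to fail

1. Step 4 (proposed new method). The electron-rich furan may act as a carbon nucleophile and rearomatise after conjugate addition instead of closing the second bond, the face discrimination by the auxiliary may be incomplete, or the silyl group may be lost instead of migrating. Fallback: an anionic annulation built from known reaction types, setting out from 6 and rejoining the route at 12. Deprotonation of 6 (the enantiomer giving the 4S product) at C5 with LiN(iPr)2 (THF, −78 °C) and addition of phenyl vinyl sulfone should give, by conjugate addition on the face away from the neighbouring phenyl group (the face selectivity known for C5 alkylation of such pyrrolidine-derived vinylogous carbamates), followed on warming by attack of the α-sulfonyl carbanion on the lactone carbonyl and loss of the ring oxygen as alkoxide (a Michael–Dieckmann sequence of the Hauser–Kraus type, here without a leaving group), (4S)-3-(trans-2,5-diphenylpyrrolidin-1-yl)-4-hydroxy-6-(phenylsulfonyl)cyclohex-2-en-1-one F1. Reductive desulfonylation of this β-keto sulfone with SmI2 (THF/MeOH, −78 °C) would give (4S)-3-(trans-2,5-diphenylpyrrolidin-1-yl)-4-hydroxycyclohex-2-en-1-one F2, and silylation (i-Pr3SiOTf, 2,6-lutidine, CH2Cl2) returns 12, which is hydrolysed as in the second stage of step 5.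

2. Step 5. The vinylogous amide, shielded by the pyrrolidine and the neighbouring silyloxy group, may hydrolyse too slowly under acid that the silyl ether tolerates, so that forcing leads to partial desilylation. Fallback: deprotection and reprotection instead of preservation, setting out from 12 (made from 10 by the palladium stage) and rejoining at 13. Treatment with 3 M HCl in dioxane at 60 °C would cleave both the enaminone and the silyl ether to (4S)-4-hydroxycyclohexane-1,3-dione F3; i-Pr3SiOTf (2.2 equiv) and 2,6-lutidine in CH2Cl2, followed by aqueous work-up that hydrolyses the enol silyl ether, would then give 13.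

3. Step 2. The acidic tetronic acid may hold the hindered, weakly basic amine as its salt, so that the condensation stalls. Fallback: addition–elimination instead of condensation, setting out from 4 and rejoining at 6. Oxalyl bromide with catalytic DMF in CH2Cl2 would convert 4 into 4-bromofuran-2(5H)-one F4, and 5 with i-Pr2NEt in MeCN at 60 °C would displace bromide at the β-carbon to give 6.

Further compounds
F1 | step 4 | (4S)-3-(trans-2,5-diphenylpyrrolidin-1-yl)-4-hydroxy-6-(phenylsulfonyl)cyclohex-2-en-1-one (C6 epimers) | O=C1C=C(N2C(c3ccccc3)CCC2c2ccccc2)[C@@H](O)CC1S(=O)(=O)c1ccccc1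
F2 | step 4 | (4S)-3-(trans-2,5-diphenylpyrrolidin-1-yl)-4-hydroxycyclohex-2-en-1-one | O=C1C=C(N2C(c3ccccc3)CCC2c2ccccc2)[C@@H](O)CC1
F3 | step 5 | (4S)-4-hydroxycyclohexane-1,3-dione | O=C1CC[C@H](O)C(=O)C1
F4 | step 2 | 4-bromofuran-2(5H)-one | BrC1=CC(=O)OC1
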